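**Retrosynthetic overview**

1. The target is traced back to a bicyclic C1 enone carrying a C7 dienoate: acetylation of the C1 hydroxyl, MeLi addition to the dienoate (tertiary alcohol), hydroxyl-directed α-epoxidation of C2=C3, and CBS reduction of the C1 ketone are the last operations.
2. The (2Z,4E)-dienyl side chain comes from a C7 ketone: one-carbon homologation to the 7α-aldehyde, alkyne, ynoate, syn addition of Me2CuLi (Z trisubstituted alkene), then oxidation/Wittig (E alkene).
3. The seven-membered ring (C10–C1–C2–C3–C4–C5–C6) is formed second, by 9-BBN hydroboration of a C6 vinyl group and B-alkyl Suzuki closure of C3–C4; the C9 oxygen is then removed by Barton–McCombie deoxygenation. The five-membered ring (C6–C7–C8–C9–C10) is present from the start as a cyclopentenone.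
4. The strategy rests on the contiguous trans,trans centres C7, C6 and C10 of the five-membered ring (C7 substituent / C5 on C6 / C1 on the methyl-bearing quaternary ring-fusion carbon C10). C6 and C10 are set in one pot by vinyl conjugate addition anti to a C7 silyloxy group and aldol at C10 anti to the new vinyl group, from (R)-4-silyloxy-2-methylcyclopentenone, vinylmagnesium bromide and (Z)-3-iodobut-2-enal.
5. The enone comes from commercial (R)-4-(tert-butyldimethylsilyloxy)cyclopentenone (α-iodination, Stille methylation); the iodoenal from ethyl but-2-ynoate (NaI/AcOH, i-Bu2AlH, MnO2).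

Key step: step 6

Remark: atoms carry the target locants throughout (C1 acetoxy carbon, C2/C3 epoxide carbons, C6 ring-fusion CH, C7 side-chain carbon, C10 quaternary ring-fusion carbon); β is the face of the C10 methyl group and α the opposite face; the uncontrolled C1 carbinol centre (and C9 between steps 8 and 10) is carried as a mixture of epimers that converges on oxidation at C1 (on deoxygenation at C9).

**Route**

Step 1
Reactants: 1 (R)-4-(tert-butyldimethylsilyloxy)cyclopent-2-en-1-one
Product: 2 (R)-4-(tert-butyldimethylsilyloxy)-2-iodocyclopent-2-en-1-one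
Conditions: I2, pyridine, CH2Cl2, 0 °C → rt
Reagents that add atoms: iodine, II
Why: α-Iodination of an enone by the pyridine/iodine addition–elimination sequence (conjugate addition of pyridine, iodination of the enolate, loss of pyridine), which is established on 4-silyloxycyclopentenones and does not touch the C4 stereocentre.

Step 2
Reactants: 2 (R)-4-(tert-butyldimethylsilyloxy)-2-iodocyclopent-2-en-1-one
Product: 3 (R)-4-(tert-butyldimethylsilyloxy)-2-methylcyclopent-2-en-1-one
Conditions: SnMe4, PdCl2(PhCN)2 (5 mol %), AsPh3, CuI, NMP, 80 °C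
Reagents that add atoms: tetramethylstannane, C[Sn](C)(C)C
Why: Stille cross-coupling of an α-iodoenone transfers methyl to C2 without added base, so the base-sensitive γ-silyloxy enone and its stereocentre survive.

Step 3
Reactants: 4 ethyl but-2-ynoate
Product: 5 ethyl (Z)-3-iodobut-2-enoate
Conditions: NaI, AcOH, 115 °C
Reagents that add atoms: sodium iodide, [Na+].[I-]
Why: Hydroiodination of an ynoate: iodide adds in conjugate fashion and the allenolate is protonated anti, which places iodine cis to the ester (Z).

Step 4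
Reactants: 5 ethyl (Z)-3-iodobut-2-enoate
Product: 6 (Z)-3-iodobut-2-en-1-ol
Conditions: i-Bu2AlH (DIBAL-H), CH2Cl2, −78 → 0 °C
Reagents that add atoms: none
Why: 1,2-Reduction of the enoate with i-Bu2AlH gives the allylic alcohol and leaves the alkenyl iodide and the Z geometry alone.

Step 5
Reactants: 6 (Z)-3-iodobut-2-en-1-ol
Product: 7 (Z)-3-iodobut-2-enal
Conditions: MnO2, CH2Cl2, rt, dark; used at once
Reagents that add atoms: none
Why: MnO2 oxidation of an allylic alcohol under neutral heterogeneous conditions keeps the Z geometry of the light- and acid-sensitive iodoenal.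

Step 6
Reactants: 3 (R)-4-(tert-butyldimethylsilyloxy)-2-methylcyclopent-2-en-1-one; 8 vinylmagnesium bromide; 7 (Z)-3-iodobut-2-enal
Product: 10 (2S,3R,4R)-4-(tert-butyldimethylsilyloxy)-2-[(Z)-1-hydroxy-3-iodobut-2-en-1-yl]-2-methyl-3-vinylcyclopentan-1-one (C1 carbinol epimers), via bromomagnesium enolate 9 (not isolated)
Conditions: 8 (1.2 equiv), CuBr·SMe2 (0.2 equiv), THF, −78 °C; then 7 (2 equiv), −78 °C; aq. NH4Cl at −78 °C
Reagents that add atoms: none
Why: The Grignard reagent transmetalates to copper and the vinylcopper species adds 1,4 to enone 3 at C6 (π-complex, trivalent copper β-adduct, reductive elimination), which leaves the regiodefined C9–C10 bromomagnesium enolate 9; this adds through C10 to the aldehyde carbon of 7 in a closed, metal-chelated six-membered transition state. The closest known reaction type is the three-component coupling of 4-silyloxycyclopentenones, that is, organocopper conjugate addition followed by trapping of the enolate with an aldehyde. No ring is closed: C5–C6 and C1–C10 are formed, and the C4=C5 vinyl group and the C3 alkenyl iodide stay in place for the later C3–C4 closure of the seven-membered ring. C6 is controlled by the C7 silyloxy group, which blocks the α-face so that the vinyl group enters β; C10 is controlled by that new vinyl group, which sends the aldehyde to the α-face and leaves the methyl group β, so the C7/C6/C10 array is trans,trans; C1 is not controlled. The step needs 1,4- over 1,2-addition (copper), reaction of the enolate at C10 before proton transfer to C8 can expel the C7 silyloxy group (regiospecific enolate generation, −78 °C throughout, cold quench), and attack on the aldehyde of 7 and not on its iodine-bearing carbon (copper kept substoichiometric, excess 7 absorbs residual Grignard reagent).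

Step 7
Reactants: 10 aldol adduct (C1 epimers)
Product: 11 C1 triisopropylsilyl ether of 10
Conditions: TIPSOTf, 2,6-lutidine, CH2Cl2, −78 → 0 °C
Reagents that add atoms: triisopropylsilyl trifluoromethanesulfonate, CC(C)[Si](C(C)C)(C(C)C)OS(=O)(=O)C(F)(F)F
Why: Silyl triflate silylation of a hindered secondary alcohol; the bulky, acid-stable triisopropylsilyl group is chosen so that the C7 tert-butyldimethylsilyl ether can later be removed in its presence.

Step 8
Reactants: 11 C1 triisopropylsilyl ether
Product: 12 C9 alcohol (C1 and C9 epimers)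
Conditions: NaBH4, MeOH/THF, 0 °C
Reagents that add atoms: none
Why: Borohydride reduction of the C9 ketone is done before the basic coupling so that no β-silyloxy ketone (C9 carbonyl, C7 silyloxy) meets base or 9-BBN; the C9 configuration is irrelevant because this oxygen is removed in step 11.

Step 9
Reactants: 12 C9 alcohol
Product: 14 trans-fused bicyclic alcohol (1-OTIPS; Δ2; 3-methyl; 7α-OTBS; 9-OH; 10β-methyl; 6α-H), via B-alkyl-9-BBN borane 13 (not isolated)
Conditions: 9-BBN (3 equiv), THF, 0 °C → rt; then Pd(dppf)Cl2 (10 mol %), AsPh3, Cs2CO3, DMF/THF/H2O, rt → 50 °C, dilute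
Reagents that add atoms: 9-borabicyclo[3.3.1]nonane, B1C2CCCC1CCC2 (its boron stays only in 13; 14 keeps one hydrogen from it)
Why: Anti-Markovnikov hydroboration of the C4=C5 vinyl group puts boron on C4, and intramolecular B-alkyl Suzuki–Miyaura coupling of this primary alkylborane with the (Z)-alkenyl iodide then forms C3–C4 and the seven-membered ring with retention of alkene geometry and without creating a stereocentre.

Step 10
Reactants: 14 bicyclic C9 alcohol
Product: 15 C9 O-(imidazol-1-ylthiocarbonyl) derivative of 14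
Conditions: 1,1'-thiocarbonyldiimidazole, DMAP (cat.), toluene, 90 °C
Reagents that add atoms: 1,1'-thiocarbonyldiimidazole, S=C(n1ccnc1)n1ccnc1
Why: Thioacylation of the C9 alcohol gives the Barton–McCombie precursor without forming a free alkoxide, which avoids silyl migration between the C7 and C9 oxygens.

Step 11
Reactants: 15 C9 thiocarbonylimidazolide
Product: 16 9-deoxy bis-silyl ether (1-OTIPS; 7α-OTBS; Δ2)
Conditions: Bu3SnH, AIBN (cat.), toluene, 100 °C
Reagents that add atoms: none
Why: Barton–McCombie deoxygenation (stannyl radical adds to C=S, the secondary C9 radical is released and takes hydrogen from Bu3SnH), placed after the coupling because an alkenyl iodide would not survive it.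

Step 12
Reactants: 16 bis-silyl ether
Product: 17 7α-alcohol (1-OTIPS retained)
Conditions: CSA (cat.), MeOH/CH2Cl2, 0 °C → rt
Reagents that add atoms: none
Why: Acid-catalysed methanolysis removes the less hindered secondary tert-butyldimethylsilyl ether while the hindered, more acid-stable triisopropylsilyl ether at C1 stays.

Step 13
Reactants: 17 7α-alcohol
Product: 18 C7 ketone (1-OTIPS; Δ2; trans ring fusion)
Conditions: Dess–Martin periodinane, CH2Cl2, 0 °C → rt
Reagents that add atoms: none
Why: Dess–Martin oxidation of the secondary alcohol under non-basic conditions, chosen so that the C6 centre next to the new ketone is not epimerised.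

Step 14
Reactants: 18 C7 ketone
Product: 19 7-(methoxymethylene) enol ether (E/Z mixture)
Conditions: Ph3P(CH2OMe)Cl, KOt-Bu, THF, 0 °C; then 18, 0 °C → rt
Reagents that add atoms: (methoxymethyl)triphenylphosphonium chloride, [Cl-].COC[P+](c1ccccc1)(c1ccccc1)c1ccccc1
Why: Wittig methoxymethylenation homologates the cyclopentanone by one carbon; the ylide is pre-formed so that carbonyl addition outruns enolisation toward C6.

Step 15
Reactants: 19 enol ether
Product: 21 7α-aldehyde (formyl group trans to C5 on C6; 1-OTIPS), via C7-epimeric aldehyde mixture 20 (not isolated)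
Conditions: 1 M HCl, THF, rt; then K2CO3 (cat.), MeOH, rt
Reagents that add atoms: water, O
Why: Acid hydrolysis of the enol ether gives the aldehyde, and base equilibration through the enolate then places the formyl group on the α-face, trans to C5 on the neighbouring C6 (the more stable trans-1,2-disubstituted cyclopentane), which sets C7.

Step 16
Reactants: 21 7α-aldehyde
Product: 22 7α-ethynyl compound
Conditions: dimethyl (1-diazo-2-oxopropyl)phosphonate, K2CO3, MeOH, 0 °C → rt
Reagents that add atoms: dimethyl (1-diazo-2-oxopropyl)phosphonate, COP(=O)(OC)C(=[N+]=[N-])C(C)=O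
Why: Ohira–Bestmann (Seyferth–Gilbert) homologation converts the aldehyde into the terminal alkyne under the same K2CO3/MeOH conditions that hold C7 at its trans equilibrium, and the alkyne is then configurationally fixed.

Step 17
Reactants: 22 7α-ethynyl compound
Product: 24 ethyl 3-(bicycle-7α-yl)prop-2-ynoate, via lithium acetylide 23 (not isolated)
Conditions: n-BuLi, THF, −78 °C; then ClCO2Et, −78 → 0 °C
Reagents that add atoms: ethyl chloroformate, CCOC(Cl)=O; n-butyllithium, [Li]CCCC (its lithium stays only in 23)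
Why: Deprotonation of the terminal alkyne and C-acylation of the lithium acetylide with a chloroformate give the ynoate.

Step 18
Reactants: 24 ynoate
Product: 25 ethyl (Z)-3-(bicycle-7α-yl)but-2-enoate
Conditions: Me2CuLi (from MeLi and CuI), THF, −78 °C; MeOH quench at −78 °C
Reagents that add atoms: lithium dimethylcuprate, [Li+].C[Cu-]C (made in the flask from methyllithium, [Li]C, and CuI)
Why: Conjugate addition of a lithium dialkylcuprate to an ynoate is a syn carbocupration, and protonation of the alkenylcopper at −78 °C with retention puts the new methyl cis to hydrogen, hence C7 cis to the ester (Z).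

Step 19
Reactants: 25 (Z)-enoate
Product: 26 (Z)-3-(bicycle-7α-yl)but-2-en-1-ol
Conditions: i-Bu2AlH (DIBAL-H), CH2Cl2, −78 °C
Reagents that add atoms: none
Why: 1,2-Reduction of the enoate with i-Bu2AlH gives the allylic alcohol without changing the alkene geometry.

Step 20
Reactants: 26 (Z)-allylic alcohol
Product: 28 ethyl (2E,4Z)-5-(bicycle-7α-yl)hexa-2,4-dienoate (1-OTIPS), via (Z)-enal 27 (not isolated)
Conditions: MnO2, Ph3P=CHCO2Et, CH2Cl2, rt
Reagents that add atoms: (ethoxycarbonylmethylene)triphenylphosphorane, CCOC(=O)C=P(c1ccccc1)(c1ccccc1)c1ccccc1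
Why: Tandem MnO2 oxidation–Wittig reaction traps the (Z)-enal as it forms with a stabilised ylide, which gives the new disubstituted alkene E and avoids isolating the isomerisation-prone enal.

Step 21
Reactants: 28 silyl-protected dienoate
Product: 29 C1 allylic alcohol dienoate (C1 epimers)
Conditions: Bu4NF, THF, rt → 45 °C
Reagents that add atoms: none
Why: Fluoride cleavage of the silyl ether (Si–F bond formation) frees the C1 hydroxyl while the dienoate and alkenes are inert.

Step 22
Reactants: 29 C1 allylic alcohol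
Product: 30 C1 enone dienoate
Conditions: Dess–Martin periodinane, CH2Cl2, 0 °C → rt
Reagents that add atoms: none
Why: Dess–Martin oxidation of the allylic alcohol converges both C1 epimers on one enone.

Step 23
Reactants: 30 C1 enone
Product: 31 1α-allylic alcohol dienoate (C1–OH trans to the C10 methyl)
Conditions: (S)-2-methyl-CBS-oxazaborolidine (0.3 equiv), catecholborane, toluene, −78 → −40 °C
Reagents that add atoms: none
Why: Corey–Bakshi–Shibata reduction: with the quaternary C10 taken as the large group, the (S)-oxazaborolidine should deliver hydride to the β-face of the C1 carbonyl (syn to the C10 methyl) against the substrate preference and set C1 with the hydroxyl α, while catecholborane at low temperature leaves the dienoate alone.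

Step 24
Reactants: 31 1α-allylic alcohol
Product: 32 1α-hydroxy-2α,3α-epoxide dienoate
Conditions: VO(acac)2 (cat.), t-BuOOH, CH2Cl2, 0 °C → rt
Reagents that add atoms: tert-butyl hydroperoxide, CC(C)(C)OO
Why: Vanadium-catalysed hydroxyl-directed epoxidation of the cyclic allylic alcohol delivers oxygen to C2=C3 from the face of the C1 hydroxyl (α), which sets C2 and C3, and the electron-poor dienoate is not epoxidised.

Step 25
Reactants: 32 epoxy alcohol dienoate
Product: 34 epoxy diol (1α-OH; side-chain tertiary OH), via lithium alkoxide methyl ketone 33 (not isolated)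
Conditions: MeLi (5 equiv), THF, −78 °C
Reagents that add atoms: methyllithium, [Li]C
Why: Double 1,2-addition of MeLi to the ester through the methyl ketone gives the tertiary alcohol; at −78 °C the trisubstituted epoxide is not opened, and the cis epoxy alkoxide cannot undergo Payne rearrangement.

Step 26
Reactants: 34 epoxy diol
Product: 35 CNP0265175.1 (target)
Conditions: Ac2O, pyridine, DMAP (cat.), CH2Cl2, 0 °C → rt
Reagents that add atoms: acetic anhydride, CC(=O)OC(C)=O
Why: DMAP-catalysed acetylation is selective for the secondary C1 hydroxyl over the tertiary side-chain hydroxyl and gives the target.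

**Compound list**

1 | (R)-4-(tert-butyldimethylsilyloxy)cyclopent-2-en-1-one | O=C1C=C[C@H](O[Si](C)(C)C(C)(C)C)C1 | starting material
2 | (R)-4-(tert-butyldimethylsilyloxy)-2-iodocyclopent-2-en-1-one | O=C1C(I)=C[C@H](O[Si](C)(C)C(C)(C)C)C1 | intermediate
3 | (R)-4-(tert-butyldimethylsilyloxy)-2-methylcyclopent-2-en-1-one | CC1=C[C@H](O[Si](C)(C)C(C)(C)C)CC1=O | intermediate
4 | ethyl but-2-ynoate | CC#CC(=O)OCC | starting material
5 | ethyl (Z)-3-iodobut-2-enoate | CCOC(=O)/C=C(C)\I | intermediate
6 | (Z)-3-iodobut-2-en-1-ol | OC/C=C(C)\I | intermediate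
7 | (Z)-3-iodobut-2-enal | O=C/C=C(C)\I | intermediate
8 | vinylmagnesium bromide | C=C[Mg]Br | starting material
9 | bromomagnesium (3R,4R)-4-(tert-butyldimethylsilyloxy)-2-methyl-3-vinylcyclopent-1-en-1-olate | CC1=C(O[Mg]Br)C[C@@H](O[Si](C)(C)C(C)(C)C)[C@@H]1C=C | intermediate
10 | (2S,3R,4R)-4-(tert-butyldimethylsilyloxy)-2-[(Z)-1-hydroxy-3-iodobut-2-en-1-yl]-2-methyl-3-vinylcyclopentan-1-one, C1 carbinol epimers | O=C1C[C@@H](O[Si](C)(C)C(C)(C)C)[C@H](C=C)[C@@]1(C)C(O)/C=C(C)\I | intermediate
11 | C1 triisopropylsilyl ether of 10 | O=C1C[C@@H](O[Si](C)(C)C(C)(C)C)[C@H](C=C)[C@@]1(C)C(O[Si](C(C)C)(C(C)C)C(C)C)/C=C(C)\I | intermediate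
12 | C9 alcohol from 11 (cyclopentanol, C1 and C9 epimers) | OC1C[C@@H](O[Si](C)(C)C(C)(C)C)[C@H](C=C)[C@@]1(C)C(O[Si](C(C)C)(C(C)C)C(C)C)/C=C(C)\I | intermediate
13 | B-alkyl-9-BBN borane from 12 (boron on C4) | OC1C[C@@H](O[Si](C)(C)C(C)(C)C)[C@H](CCB2C3CCCC2CCC3)[C@@]1(C)C(O[Si](C(C)C)(C(C)C)C(C)C)/C=C(C)\I | intermediate
14 | trans-fused bicyclic alcohol: 1-OTIPS (C1 epimers), C2=C3, 3-methyl, 7α-OTBS, 9-OH (C9 epimers), 10β-methyl, 6α-H | CC(C)[Si](C(C)C)(C(C)C)OC1C=C(C)CC[C@H]2[C@H](O[Si](C)(C)C(C)(C)C)CC(O)[C@]12C | intermediate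
15 | C9 O-(imidazol-1-ylthiocarbonyl) derivative of 14 | CC(C)[Si](C(C)C)(C(C)C)OC1C=C(C)CC[C@H]2[C@H](O[Si](C)(C)C(C)(C)C)CC(OC(=S)n3ccnc3)[C@]12C | intermediate
16 | 9-deoxy bicycle: 1-OTIPS, 7α-OTBS, C2=C3, trans-fused | CC(C)[Si](C(C)C)(C(C)C)OC1C=C(C)CC[C@H]2[C@H](O[Si](C)(C)C(C)(C)C)CC[C@]12C | intermediate
17 | 7α-alcohol: 1-OTIPS, 7α-OH | CC(C)[Si](C(C)C)(C(C)C)OC1C=C(C)CC[C@H]2[C@H](O)CC[C@]12C | intermediate
18 | C7 ketone: 1-OTIPS, 7-oxo, 6α-H, 10β-methyl | CC(C)[Si](C(C)C)(C(C)C)OC1C=C(C)CC[C@H]2C(=O)CC[C@]12C | intermediate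
19 | 7-(methoxymethylene) enol ether, E/Z mixture | CC(C)[Si](C(C)C)(C(C)C)OC1C=C(C)CC[C@H]2C(=COC)CC[C@]12C | intermediate
20 | 7-formyl bicycle, C7 epimer mixture | CC(C)[Si](C(C)C)(C(C)C)OC1C=C(C)CC[C@H]2C(C=O)CC[C@]12C | intermediate
21 | 7α-formyl bicycle (formyl trans to C5), 1-OTIPS | CC(C)[Si](C(C)C)(C(C)C)OC1C=C(C)CC[C@H]2[C@H](C=O)CC[C@]12C | intermediate
22 | 7α-ethynyl bicycle, 1-OTIPS | CC(C)[Si](C(C)C)(C(C)C)OC1C=C(C)CC[C@H]2[C@H](C#C)CC[C@]12C | intermediate
23 | lithium acetylide of 22 | CC(C)[Si](C(C)C)(C(C)C)OC1C=C(C)CC[C@H]2[C@H](C#C[Li])CC[C@]12C | intermediate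
24 | ethyl 3-(bicycle-7α-yl)prop-2-ynoate, 1-OTIPS | CC(C)[Si](C(C)C)(C(C)C)OC1C=C(C)CC[C@H]2[C@H](C#CC(=O)OCC)CC[C@]12C | intermediate
25 | ethyl (Z)-3-(bicycle-7α-yl)but-2-enoate, 1-OTIPS | CC(C)[Si](C(C)C)(C(C)C)OC1C=C(C)CC[C@H]2[C@H](/C(C)=C\C(=O)OCC)CC[C@]12C | intermediate
26 | (Z)-3-(bicycle-7α-yl)but-2-en-1-ol, 1-OTIPS | CC(C)[Si](C(C)C)(C(C)C)OC1C=C(C)CC[C@H]2[C@H](/C(C)=C\CO)CC[C@]12C | intermediate
27 | (Z)-3-(bicycle-7α-yl)but-2-enal, 1-OTIPS | CC(C)[Si](C(C)C)(C(C)C)OC1C=C(C)CC[C@H]2[C@H](/C(C)=C\C=O)CC[C@]12C | intermediate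
28 | ethyl (2E,4Z)-5-(bicycle-7α-yl)hexa-2,4-dienoate, 1-OTIPS | CC(C)[Si](C(C)C)(C(C)C)OC1C=C(C)CC[C@H]2[C@H](/C(C)=C\C=C\C(=O)OCC)CC[C@]12C | intermediate
29 | 1-hydroxy dienoate, C1 epimers | OC1C=C(C)CC[C@H]2[C@H](/C(C)=C\C=C\C(=O)OCC)CC[C@]12C | intermediate
30 | 1-oxo dienoate (C1 enone, C2=C3) | O=C1C=C(C)CC[C@H]2[C@H](/C(C)=C\C=C\C(=O)OCC)CC[C@]12C | intermediate
31 | 1α-hydroxy dienoate (C1–OH trans to C10 methyl) | O[C@@H]1C=C(C)CC[C@H]2[C@H](/C(C)=C\C=C\C(=O)OCC)CC[C@]12C | intermediate
32 | 1α-hydroxy-2α,3α-epoxy dienoate | O[C@@H]1[C@@H]2O[C@]2(C)CC[C@H]2[C@H](/C(C)=C\C=C\C(=O)OCC)CC[C@]12C | intermediate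
33 | lithium 1α-alkoxide of the 2α,3α-epoxy (3E,5Z)-dienyl methyl ketone | [Li]O[C@@H]1[C@@H]2O[C@]2(C)CC[C@H]2[C@H](/C(C)=C\C=C\C(C)=O)CC[C@]12C | intermediate
34 | epoxy diol: 1α-OH, 2α,3α-epoxide, 7α-[(2Z,4E)-6-hydroxy-6-methylhepta-2,4-dien-2-yl] | O[C@@H]1[C@@H]2O[C@]2(C)CC[C@H]2[C@H](/C(C)=C\C=C\C(C)(C)O)CC[C@]12C | intermediate
35 | CNP0265175.1 | CC(=O)O[C@@H]1[C@@H]2O[C@]2(C)CC[C@H]2[C@H](/C(C)=C\C=C\C(C)(C)O)CC[C@]12C | target

**Step count and risks**

Total step count: 26. Longest linear sequence: 24 steps (steps 3–5, then 6–26, from ethyl but-2-ynoate 4).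

Steps most likely to fail:

Step 6 (key step). The hindered tetrasubstituted enolate may react too slowly with the aldehyde, so that proton transfer toward C8 and loss of the C7 silyloxy group, or consumption of the iodoenal by residual organometallic at its iodine-bearing carbon, compete with the aldol. The fallback sets out from 3 and returns at 10; it separates the two bond formations. The conjugate addition is run with Me3SiCl present, so the enolate is captured as (3R,4R)-4-(tert-butyldimethylsilyloxy)-2-methyl-1-(trimethylsilyloxy)-3-vinylcyclopent-1-ene F1, which is isolated free of copper and magnesium salts. MeLi in THF then cleaves the O–Si bond to regenerate the regiodefined lithium (3R,4R)-4-(tert-butyldimethylsilyloxy)-2-methyl-3-vinylcyclopent-1-en-1-olate F2, which is treated with 7 at −78 °C and should give 10 with the same anti-to-vinyl facial course.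

Step 9. Transmetalation and reductive elimination in the medium-ring closure may be slow, so that protodeboronation, β-hydride elimination or intermolecular coupling take over. The fallback sets out from 3 and returns at 14; it closes the seven-membered ring by olefin metathesis at C2=C3 in place of cross-coupling at C3–C4. Copper-catalysed addition of 3-methylbut-3-enylmagnesium bromide to 3 gives bromomagnesium (3R,4R)-4-(tert-butyldimethylsilyloxy)-2-methyl-3-(3-methylbut-3-enyl)cyclopent-1-en-1-olate F3, which is trapped with acrolein as (2S,3R,4R)-4-(tert-butyldimethylsilyloxy)-2-(1-hydroxyprop-2-enyl)-2-methyl-3-(3-methylbut-3-enyl)cyclopentan-1-one F4. Silylation (TIPSOTf, 2,6-lutidine) gives its triisopropylsilyl ether F5 and NaBH4 reduction the corresponding C9 alcohol F6. Ring-closing metathesis with the second-generation Grubbs catalyst RuCl2(=CHPh)(PCy3)(H2IMes) in toluene at 80 °C should then form the trisubstituted C2=C3 alkene and give 14.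

Step 23. Catalyst and substrate preferences oppose each other (hydride delivery anti to the C10 methyl is the substrate's choice), so facial selectivity may be poor or the hindered ketone may react sluggishly. The fallback sets out from 30 and returns at 31; it uses substrate control followed by inversion. Luche reduction (NaBH4, CeCl3·7H2O, MeOH, −78 °C) should give the 1β-hydroxy dienoate F7 by hydride attack anti to the C10 methyl. Mitsunobu reaction with 4-nitrobenzoic acid (PPh3, diisopropyl azodicarboxylate, toluene) inverts C1 to the 1α 4-nitrobenzoate F8, and ethanolysis (K2CO3, EtOH) releases 31.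

Further compounds
F1 | step 6 | (3R,4R)-4-(tert-butyldimethylsilyloxy)-2-methyl-1-(trimethylsilyloxy)-3-vinylcyclopent-1-ene | CC1=C(O[Si](C)(C)C)C[C@@H](O[Si](C)(C)C(C)(C)C)[C@@H]1C=C
F2 | step 6 | lithium (3R,4R)-4-(tert-butyldimethylsilyloxy)-2-methyl-3-vinylcyclopent-1-en-1-olate | CC1=C(O[Li])C[C@@H](O[Si](C)(C)C(C)(C)C)[C@@H]1C=C
F3 | step 9 | bromomagnesium (3R,4R)-4-(tert-butyldimethylsilyloxy)-2-methyl-3-(3-methylbut-3-enyl)cyclopent-1-en-1-olate | CC1=C(O[Mg]Br)C[C@@H](O[Si](C)(C)C(C)(C)C)[C@@H]1CCC(C)=C
F4 | step 9 | (2S,3R,4R)-4-(tert-butyldimethylsilyloxy)-2-(1-hydroxyprop-2-enyl)-2-methyl-3-(3-methylbut-3-enyl)cyclopentan-1-one, C1 carbinol epimers | O=C1C[C@@H](O[Si](C)(C)C(C)(C)C)[C@H](CCC(C)=C)[C@@]1(C)C(O)C=C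
F5 | step 9 | C1 triisopropylsilyl ether of F4 | O=C1C[C@@H](O[Si](C)(C)C(C)(C)C)[C@H](CCC(C)=C)[C@@]1(C)C(O[Si](C(C)C)(C(C)C)C(C)C)C=C
F6 | step 9 | C9 alcohol from F5 | OC1C[C@@H](O[Si](C)(C)C(C)(C)C)[C@H](CCC(C)=C)[C@@]1(C)C(O[Si](C(C)C)(C(C)C)C(C)C)C=C
F7 | step 23 | 1β-hydroxy dienoate (C1 epimer of 31) | O[C@H]1C=C(C)CC[C@H]2[C@H](/C(C)=C\C=C\C(=O)OCC)CC[C@]12C
F8 | step 23 | 1α 4-nitrobenzoate of the dienoate | O=C(O[C@@H]1C=C(C)CC[C@H]2[C@H](/C(C)=C\C=C\C(=O)OCC)CC[C@]12C)c1ccc(cc1)[N+](=O)[O-]
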